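## Retrosynthetic overview

- Last disconnection: the ester C–O bond, giving linoleic acid and the (S)-configured monocyclic diterpenol (Steglich esterification).
- Ring C1–side-chain bond (C1 is the only stereocentre): anti-SN2′ coupling of a C11 homoallylic Grignard reagent (geraniol plus one carbon) with the picolinate of (S)-2,4,4-trimethylcyclohex-2-en-1-ol. The C–O bond on ring C3 (the carbon that ends as the olefinic CH) is not in the target: it is set by CBS reduction, passes its chirality 1,3 to C1, and is cleaved in the same event that places the C2=C3 double bond.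
- The only ring is formed first: 2,4,4-trimethylcyclohex-2-en-1-one from isobutyraldehyde and ethyl vinyl ketone by a one-pot Robinson annulation that makes ring bonds C5–C6 (CH2–CMe2) and C1–C2 (CH–C(CH3)).
- Enabling feature: in the 2,6,6-trimethylcyclohex-2-enyl ring the quaternary gem-dimethyl carbon C6 sits next to the H-bearing C1, and C1–C2(CH3)=C3 is an allylic triad that can carry a temporary oxygen on C3. C6/C1 then map onto the α-carbon/carbonyl carbon of an aldehyde with a single α-hydrogen, and C5–C4–C3(=O)–C2–CH3 onto a vinyl ketone, so only one Michael addition and only a six-membered aldol closure are possible.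

Key step: step 1

Remark: ring locants are those of the 2,6,6-trimethylcyclohex-2-en-1-yl unit of the target, whose stereocentre C1 is (S) as read from the SMILES; isobutyraldehyde, ethyl vinyl ketone, geraniol and linoleic acid are taken as commercial.

## Route

Step 1
Reactants: 1 isobutyraldehyde (2-methylpropanal); 2 ethyl vinyl ketone (pent-1-en-3-one)
Product: 4 2,4,4-trimethylcyclohex-2-en-1-one, via 2,2-dimethyl-5-oxoheptanal 3 (not isolated)
Conditions: H2SO4 (cat.), neat, 45–50 °C; then toluene, reflux, Dean–Stark
Reagents that add atoms: none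
Why: Acid-catalysed Robinson annulation: the enol of 1 (its single α-carbon, the future gem-dimethyl carbon) adds in a Michael fashion to the CH2 terminus of protonated 2 (first bond, CH2–CMe2) to give ketoaldehyde 3, whose ethyl ketone enolises towards its CH2 group and attacks the aldehyde carbon (second bond), and loss of water leaves that bond as the conjugated C(CH3)=CH double bond of 4. The closest known reaction type is the one-pot acid-catalysed annulation of α,α-dialkyl aldehydes with vinyl ketones. The single ring is closed by a 6-(enolendo)-exo-trig aldol addition followed by dehydration. No stereocentre is created; the step delivers a prochiral enone whose β-carbon is the later stereocentre and whose carbonyl oxygen is the temporary handle for steps 2 and 10. The step needs chemoselectivity (one Michael addition, no crossed aldol of 1) and a single aldol regiochemistry. The substrate secures both: 1 has one α-hydrogen and is non-enolisable after the Michael step, and the other α-CH2 of the ketone could only close a cyclobutane.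

Step 2
Reactants: 4 2,4,4-trimethylcyclohex-2-en-1-one
Product: 5 (1S)-2,4,4-trimethylcyclohex-2-en-1-ol
Conditions: (R)-2-methyl-CBS-oxazaborolidine (15 mol%), BH3·SMe2, THF, −20 °C; then MeOH, aq. NH4Cl
Reagents that add atoms: none
Why: Corey–Bakshi–Shibata reduction in which the methyl-bearing olefinic carbon acts as the large group and the ring CH2 as the small one, so the (R)-catalyst (the enantiomer that reduces acetophenone to (S)-1-phenylethanol) should deliver hydride to the carbonyl face that gives the (S)-carbinol, the new stereocentre, with 1,2-reduction favoured over hydroboration at low temperature.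

Step 3
Reactants: 5 (1S)-2,4,4-trimethylcyclohex-2-en-1-ol
Product: 6 (1S)-2,4,4-trimethylcyclohex-2-en-1-yl pyridine-2-carboxylate
Conditions: picolinic acid, DCC, DMAP (cat.), CH2Cl2, 0 °C → rt
Reagents that add atoms: picolinic acid, OC(=O)c1ccccn1
Why: Steglich esterification through the O-acylisourea and the acylpyridinium ion, which does not touch the carbinol C–O bond, so the (S)-configuration is retained.

Step 4
Reactants: 7 geraniol
Product: 8 tert-butyl{[(2E)-3,7-dimethylocta-2,6-dien-1-yl]oxy}dimethylsilane
Conditions: TBSCl, imidazole, DMF, 0 °C → rt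
Reagents that add atoms: tert-butyldimethylsilyl chloride, CC(C)(C)[Si](C)(C)Cl
Why: Standard silylation of a primary alcohol, giving an ether that should tolerate the later oxidation, ylide, borane and Grignard steps.

Step 5
Reactants: 8 tert-butyl{[(2E)-3,7-dimethylocta-2,6-dien-1-yl]oxy}dimethylsilane
Product: 9 (2E,6E)-8-{[tert-butyl(dimethyl)silyl]oxy}-2,6-dimethylocta-2,6-dien-1-ol
Conditions: SeO2 (cat.), t-BuOOH, salicylic acid (cat.), CH2Cl2, rt
Reagents that add atoms: SeO2, O=[Se]=O (catalytic oxygen carrier); tert-butyl hydroperoxide, CC(C)(C)OO (terminal oxygen source)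
Why: SeO2 allylic oxidation (ene reaction, then 2,3-sigmatropic shift) should attack the more electron-rich terminal trisubstituted olefin at its (E)-methyl group and give the (E)-allylic alcohol, the olefin next to the silyloxymethyl group being deactivated.

Step 6
Reactants: 9 (2E,6E)-8-{[tert-butyl(dimethyl)silyl]oxy}-2,6-dimethylocta-2,6-dien-1-ol
Product: 10 (2E,6E)-8-{[tert-butyl(dimethyl)silyl]oxy}-2,6-dimethylocta-2,6-dienal
Conditions: MnO2, CH2Cl2, rt
Reagents that add atoms: none
Why: Manganese dioxide oxidises only the primary allylic alcohol to the conjugated aldehyde and should leave the silyl ether and the (E)-olefins unchanged.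

Step 7
Reactants: 10 (2E,6E)-8-{[tert-butyl(dimethyl)silyl]oxy}-2,6-dimethylocta-2,6-dienal
Product: 11 tert-butyl{[(2E,6E)-3,7-dimethylnona-2,6,8-trien-1-yl]oxy}dimethylsilane
Conditions: Ph3PCH3Br, KOtBu, THF, 0 °C → rt
Reagents that add atoms: methyltriphenylphosphonium bromide, C[P+](c1ccccc1)(c1ccccc1)c1ccccc1.[Br-] (supplies the CH2 group)
Why: Wittig methylenation of the enal with the unstabilised ylide should give the terminal 1,3-diene without affecting the existing (E)-trisubstituted olefins.

Step 8
Reactants: 11 tert-butyl{[(2E,6E)-3,7-dimethylnona-2,6,8-trien-1-yl]oxy}dimethylsilane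
Product: 13 (3E,7E)-9-{[tert-butyl(dimethyl)silyl]oxy}-3,7-dimethylnona-3,7-dien-1-ol, via B-alkyl-9-BBN 12 (not isolated)
Conditions: 9-BBN, THF, 0 °C → rt; then NaOH, H2O2, 0 °C
Reagents that add atoms: hydrogen peroxide, OO (supplies the hydroxyl oxygen)
Why: Hydroboration–oxidation in which the bulky dialkylborane adds anti-Markovnikov to the only monosubstituted double bond, the vinyl end of the diene, much faster than to the trisubstituted olefins, and oxidation with retention gives the homoallylic alcohol.

Step 9
Reactants: 13 (3E,7E)-9-{[tert-butyl(dimethyl)silyl]oxy}-3,7-dimethylnona-3,7-dien-1-ol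
Product: 14 {[(2E,6E)-9-bromo-3,7-dimethylnona-2,6-dien-1-yl]oxy}(tert-butyl)dimethylsilane
Conditions: CBr4, PPh3, 2,6-lutidine, CH2Cl2, 0 °C
Reagents that add atoms: carbon tetrabromide, BrC(Br)(Br)Br
Why: The Appel reaction converts the primary alcohol into the bromide under buffered, near-neutral conditions that should leave the allylic silyl ether and both (E)-olefins intact.

Step 10
Reactants: 14 {[(2E,6E)-9-bromo-3,7-dimethylnona-2,6-dien-1-yl]oxy}(tert-butyl)dimethylsilane; 6 (1S)-2,4,4-trimethylcyclohex-2-en-1-yl pyridine-2-carboxylate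
Product: 16 tert-butyl(dimethyl){[(2E,6E)-3,7-dimethyl-9-[(1S)-2,6,6-trimethylcyclohex-2-en-1-yl]nona-2,6-dien-1-yl]oxy}silane, via alkylmagnesium bromide 15 (not isolated)
Conditions: Mg, THF, rt; CuBr·SMe2 (50 mol%), THF, −40 °C; then 6, −40 → 0 °C; aq. NH4Cl
Reagents that add atoms: none
Why: Copper-mediated anti-SN2′ allylic substitution of a secondary allylic picolinate by a Grignard reagent, in which magnesium chelated by the pyridine nitrogen and the carbonyl oxygen activates the leaving group and the organocopper adds at the γ-carbon on the face opposite to the C–O bond (reductive elimination from the γ-σ-allyl trivalent copper species), so the (S)-carbinol centre is translated by 1,3-chirality transfer into the (S)-configured ring CH while the double bond moves into the C(CH3)=CH position of the target.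

Step 11
Reactants: 16 tert-butyl(dimethyl){[(2E,6E)-3,7-dimethyl-9-[(1S)-2,6,6-trimethylcyclohex-2-en-1-yl]nona-2,6-dien-1-yl]oxy}silane
Product: 17 (2E,6E)-3,7-dimethyl-9-[(1S)-2,6,6-trimethylcyclohex-2-en-1-yl]nona-2,6-dien-1-ol
Conditions: TBAF, THF, 0 °C → rt
Reagents that add atoms: none
Why: Fluoride cleaves the Si–O bond selectively, the trisubstituted olefins and the stereocentre being inert to these conditions.

Step 12
Reactants: 17 (2E,6E)-3,7-dimethyl-9-[(1S)-2,6,6-trimethylcyclohex-2-en-1-yl]nona-2,6-dien-1-ol; 18 linoleic acid ((9Z,12Z)-octadeca-9,12-dienoic acid)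
Product: 19 (2E,6E)-3,7-dimethyl-9-[(1S)-2,6,6-trimethylcyclohex-2-en-1-yl]nona-2,6-dien-1-yl (9Z,12Z)-octadeca-9,12-dienoate
Conditions: EDC·HCl, DMAP (cat.), CH2Cl2, 0 °C → rt
Reagents that add atoms: none
Why: Steglich esterification under neutral conditions at or below room temperature should join the primary allylic alcohol with linoleic acid without migration or isomerisation of the skipped (Z,Z)-diene.

## Compound list

1 | isobutyraldehyde (2-methylpropanal) | CC(C)C=O | starting material
2 | ethyl vinyl ketone (pent-1-en-3-one) | CCC(=O)C=C | starting material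
3 | 2,2-dimethyl-5-oxoheptanal | CCC(=O)CCC(C)(C)C=O | intermediate
4 | 2,4,4-trimethylcyclohex-2-en-1-one | CC1=CC(C)(C)CCC1=O | intermediate
5 | (1S)-2,4,4-trimethylcyclohex-2-en-1-ol | O[C@@H]1C(C)=CC(C)(C)CC1 | intermediate
6 | (1S)-2,4,4-trimethylcyclohex-2-en-1-yl pyridine-2-carboxylate | O=C(O[C@@H]1C(C)=CC(C)(C)CC1)c1ccccn1 | intermediate
7 | geraniol ((2E)-3,7-dimethylocta-2,6-dien-1-ol) | CC(C)=CCC/C(C)=C/CO | starting material
8 | tert-butyl{[(2E)-3,7-dimethylocta-2,6-dien-1-yl]oxy}dimethylsilane | CC(C)=CCC/C(C)=C/CO[Si](C)(C)C(C)(C)C | intermediate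
9 | (2E,6E)-8-{[tert-butyl(dimethyl)silyl]oxy}-2,6-dimethylocta-2,6-dien-1-ol | OC/C(C)=C/CC/C(C)=C/CO[Si](C)(C)C(C)(C)C | intermediate
10 | (2E,6E)-8-{[tert-butyl(dimethyl)silyl]oxy}-2,6-dimethylocta-2,6-dienal | O=C/C(C)=C/CC/C(C)=C/CO[Si](C)(C)C(C)(C)C | intermediate
11 | tert-butyl{[(2E,6E)-3,7-dimethylnona-2,6,8-trien-1-yl]oxy}dimethylsilane | C=C/C(C)=C/CC/C(C)=C/CO[Si](C)(C)C(C)(C)C | intermediate
12 | 9-[(3E,7E)-9-{[tert-butyl(dimethyl)silyl]oxy}-3,7-dimethylnona-3,7-dien-1-yl]-9-borabicyclo[3.3.1]nonane | C1CCC2CCCC1B2CC/C(C)=C/CC/C(C)=C/CO[Si](C)(C)C(C)(C)C | intermediate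
13 | (3E,7E)-9-{[tert-butyl(dimethyl)silyl]oxy}-3,7-dimethylnona-3,7-dien-1-ol | OCC/C(C)=C/CC/C(C)=C/CO[Si](C)(C)C(C)(C)C | intermediate
14 | {[(2E,6E)-9-bromo-3,7-dimethylnona-2,6-dien-1-yl]oxy}(tert-butyl)dimethylsilane | BrCC/C(C)=C/CC/C(C)=C/CO[Si](C)(C)C(C)(C)C | intermediate
15 | [(3E,7E)-9-{[tert-butyl(dimethyl)silyl]oxy}-3,7-dimethylnona-3,7-dien-1-yl]magnesium bromide | Br[Mg]CC/C(C)=C/CC/C(C)=C/CO[Si](C)(C)C(C)(C)C | intermediate
16 | tert-butyl(dimethyl){[(2E,6E)-3,7-dimethyl-9-[(1S)-2,6,6-trimethylcyclohex-2-en-1-yl]nona-2,6-dien-1-yl]oxy}silane | CC(C)(C)[Si](C)(C)OC/C=C(\C)CC/C=C(\C)CC[C@@H]1C(C)=CCCC1(C)C | intermediate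
17 | (2E,6E)-3,7-dimethyl-9-[(1S)-2,6,6-trimethylcyclohex-2-en-1-yl]nona-2,6-dien-1-ol | OC/C=C(\C)CC/C=C(\C)CC[C@@H]1C(C)=CCCC1(C)C | intermediate
18 | linoleic acid ((9Z,12Z)-octadeca-9,12-dienoic acid) | CCCCC/C=C\C/C=C\CCCCCCCC(=O)O | starting material
19 | (2E,6E)-3,7-dimethyl-9-[(1S)-2,6,6-trimethylcyclohex-2-en-1-yl]nona-2,6-dien-1-yl (9Z,12Z)-octadeca-9,12-dienoate | CCCCC/C=C\C/C=C\CCCCCCCC(=O)OC/C=C(\C)CC/C=C(\C)CC[C@@H]1C(C)=CCCC1(C)C | target

## Step count and risks

Total step count: 12. Longest linear sequence: 9 steps (steps 4 to 12, from geraniol); the ring branch (steps 1 to 3) joins at step 10.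

Steps most likely to fail:

1. Step 10. The organocopper may attack the carbinol carbon instead of the γ-carbon, or add only slowly at the γ-carbon next to the quaternary centre, which would erode regio- and stereochemical fidelity. Slow homoallyl–cyclopropylcarbinyl equilibration of the Grignard reagent could also scramble the geometry of its nearer olefin. The fallback sets out from enone 4 and Grignard reagent 15 and comes back at 16. A copper-catalysed enantioselective conjugate addition (CuBr·SMe2, chiral ferrocenyl diphosphine of the Josiphos type, the ligand enantiomer chosen for attack on the face that leads to the (S)-centre, t-BuOMe, −78 °C) should give the bromomagnesium enolate bromomagnesium (3S)-3-[(3E,7E)-9-{[tert-butyl(dimethyl)silyl]oxy}-3,7-dimethylnona-3,7-dien-1-yl]-2,4,4-trimethylcyclohex-1-en-1-olate F1. This is trapped in the same flask with N-(5-chloro-2-pyridyl)triflimide as the enol triflate (3S)-3-[(3E,7E)-9-{[tert-butyl(dimethyl)silyl]oxy}-3,7-dimethylnona-3,7-dien-1-yl]-2,4,4-trimethylcyclohex-1-en-1-yl trifluoromethanesulfonate F2. Palladium-catalysed formate reduction (Pd(OAc)2, PPh3, Bu3N, HCO2H, DMF, 60 °C) of the triflate then gives 16. The double-bond position is fixed by the regiospecific enolate, and the stereocentre is set by the ligand instead of by chirality transfer.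

2. Step 2. Uncatalysed borane reduction or competing hydroboration of the enone double bond may lower the enantiomeric purity of the carbinol on which the whole stereochemical relay rests. The fallback sets out from 4 and comes back at 5. Luche reduction (NaBH4, CeCl3·7H2O, MeOH, 0 °C) should give racemic 2,4,4-trimethylcyclohex-2-en-1-ol F3. Lipase-catalysed kinetic resolution (Candida antarctica lipase B, vinyl acetate, hexane, rt) should acetylate the (R)-enantiomer to (1R)-2,4,4-trimethylcyclohex-2-en-1-yl acetate F4, and the unreacted (S)-alcohol 5 is separated by chromatography.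

3. Step 1. Polymerisation of the vinyl ketone and acid-induced self-condensation may consume the components before the Michael step, so that little material reaches ring closure. The fallback sets out from 1 and 2 and comes back at 4. Aldehyde 1 is condensed with pyrrolidine (toluene, Dean–Stark) to the enamine 1-(2-methylprop-1-en-1-yl)pyrrolidine F5. Addition of F5 to 2 at 0 °C → rt should give the cycloadduct 6-ethyl-3,3-dimethyl-2-(pyrrolidin-1-yl)-3,4-dihydro-2H-pyran F6. Hydrolysis (aq. AcOH/NaOAc) releases ketoaldehyde 3, which is isolated and cyclised separately by base-mediated aldol condensation (KOH, MeOH, rt) to 4.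

Further compounds
F1 | step 10 | bromomagnesium (3S)-3-[(3E,7E)-9-{[tert-butyl(dimethyl)silyl]oxy}-3,7-dimethylnona-3,7-dien-1-yl]-2,4,4-trimethylcyclohex-1-en-1-olate | CC(C)(C)[Si](C)(C)OC/C=C(\C)CC/C=C(\C)CC[C@@H]1C(C)=C(O[Mg]Br)CCC1(C)C
F2 | step 10 | (3S)-3-[(3E,7E)-9-{[tert-butyl(dimethyl)silyl]oxy}-3,7-dimethylnona-3,7-dien-1-yl]-2,4,4-trimethylcyclohex-1-en-1-yl trifluoromethanesulfonate | CC(C)(C)[Si](C)(C)OC/C=C(\C)CC/C=C(\C)CC[C@@H]1C(C)=C(OS(=O)(=O)C(F)(F)F)CCC1(C)C
F3 | step 2 | rac-2,4,4-trimethylcyclohex-2-en-1-ol | OC1C(C)=CC(C)(C)CC1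
F4 | step 2 | (1R)-2,4,4-trimethylcyclohex-2-en-1-yl acetate | CC(=O)O[C@H]1C(C)=CC(C)(C)CC1
F5 | step 1 | 1-(2-methylprop-1-en-1-yl)pyrrolidine | CC(C)=CN1CCCC1
F6 | step 1 | 6-ethyl-3,3-dimethyl-2-(pyrrolidin-1-yl)-3,4-dihydro-2H-pyran | CCC1=CCC(C)(C)C(N2CCCC2)O1
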